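The seven-membered ring is closed last by a carbene cyclopropanation/divinylcyclopropane–cycloheptadiene cascade. In ring B (C1, C5–C10; daucane numbering) the alkene C8=C9 and the C5–C6 bond are separated only by methylene C7, so ring B is the Cope product of a cis-divinylcyclopropane C6–C7–C8. Release of its strain forges the most hindered bond, C1–C10, at the quaternary ring-fusion carbon and sets C1 and C10 together. The precursor is a cyclopentenyl carbene, made from an aldehyde hydrazone cut out of (R)-terpinen-4-ol (which supplies C4), plus an acyclic dienyl tiglate carrying the C8 methyl and the C10 ester. Hydroboration of the resulting C5=C6 alkene then sets C5 and C6.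

Key step: step 6

Numbering used for all intermediates (daucane): C1 quaternary ring-fusion carbon (CH3), C2/C3 ring A methylenes, C4 carbinol carbon (isopropyl), C5 ring-fusion CH, C6 CH–O-aroyl, C7 CH2, C8 C(CH3)=, C9 =CH, C10 CH–O-tigloyl; ring A = cyclopentane, ring B = cycloheptene.

Remark: the 2-methylbut-2-enoate of the target is E (tigloyl); (R)-(−)-terpinen-4-ol is assumed to be purchased in high enantiomeric purity.

Step 1
Reactants: 1 (R)-(−)-terpinen-4-ol
Product: 2 triethyl{[(1R)-4-methyl-1-(propan-2-yl)cyclohex-3-en-1-yl]oxy}silane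
Conditions: TESOTf, 2,6-lutidine, CH2Cl2, −78 → 0 °C
Reagents that add atoms: triethylsilyl trifluoromethanesulfonate, CC[Si](CC)(CC)OS(=O)(=O)C(F)(F)F
Why: A silyl triflate with a hindered pyridine base silylates even tertiary alcohols (standard silyl ether formation); the C4 stereocentre is untouched, and the ether later prevents loss of this oxygen in step 3 and O–H insertion in step 6.

Step 2
Reactants: 2 silyl ether
Product: 4 keto aldehyde (3R)-6-oxo-3-(propan-2-yl)-3-[(triethylsilyl)oxy]heptanal, via secondary ozonide 3 (not isolated)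
Conditions: O3, CH2Cl2, −78 °C; then Me2S, −78 °C → rt
Reagents that add atoms: ozone, [O-][O+]=O
Why: Ozonolysis (1,3-dipolar cycloaddition/cycloreversion to the ozonide, then reduction by Me2S) cleaves the only C=C bond, between future C1 (methyl ketone) and future C6 (aldehyde), and leaves the C4 stereocentre untouched.

Step 3
Reactants: 4 keto aldehyde
Product: 6 enal (5S)-2-methyl-5-(propan-2-yl)-5-[(triethylsilyl)oxy]cyclopent-1-ene-1-carbaldehyde, via aldol adduct 5 (not isolated)
Conditions: piperidine (0.2 equiv), AcOH (0.2 equiv), PhMe, 4 Å MS, rt → 50 °C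
Reagents that add atoms: none
Why: Amine-catalysed intramolecular aldol condensation: the enamine of the aldehyde (C5 nucleophile) adds to the methyl ketone (C1) in the five-membered mode known for 6-oxoheptanals, and the new free tertiary hydroxyl should be lost in preference to the silylated one to give the conjugated enal; no new stereocentre remains.

Step 4
Reactants: 6 enal
Product: 7 N'-{(E)-[(5S)-2-methyl-5-(propan-2-yl)-5-[(triethylsilyl)oxy]cyclopent-1-en-1-yl]methylidene}-2-(trifluoromethyl)benzenesulfonohydrazide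
Conditions: 2-(trifluoromethyl)benzenesulfonohydrazide, THF, MgSO4, rt
Reagents that add atoms: 2-(trifluoromethyl)benzenesulfonohydrazide, NNS(=O)(=O)c1ccccc1C(F)(F)F
Why: Condensation of the aldehyde with the sulfonyl hydrazide gives the N-sulfonylhydrazone, a bench-stable precursor of the alkenyldiazomethane (Bamford–Stevens-type chemistry); the tetrasubstituted alkene blocks conjugate addition.

Step 5
Reactants: 8 3-methylbut-2-enal (prenal); 9 (2E)-2-methylbut-2-enoyl chloride (tigloyl chloride)
Product: 11 (1E)-3-methylbuta-1,3-dien-1-yl (2E)-2-methylbut-2-enoate, via potassium dienolate 10 (not isolated)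
Conditions: KOtBu, THF, −78 °C; then 9, −78 → 0 °C
Reagents that add atoms: none
Why: γ-Deprotonation of prenal gives the extended potassium dienolate, which acid chlorides acylate on oxygen to the 1-acyloxy-1,3-diene, expected mainly as the E isomer (purified by distillation); the E enol ester geometry is what later places the C10 oxygen trans to the C1 methyl.

Step 6
Reactants: 7 N-sulfonylhydrazone; 11 dienyl tiglate
Product: 15 (3S,8R,8aS)-6,8a-dimethyl-3-(propan-2-yl)-3-[(triethylsilyl)oxy]-1,2,3,5,8,8a-hexahydroazulen-8-yl (2E)-2-methylbut-2-enoate, via sodium salt 12 (not isolated), via alkenyldiazomethane 13 (not isolated), via cis-divinylcyclopropane 14 (not isolated)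
Conditions: NaH, CH2Cl2, 0 °C; Rh2(OAc)4 (2 mol %), 11 (3 equiv), 30 °C; then xylene, 140 °C
Reagents that add atoms: none
Why: The sodium salt 12 loses sulfinate to give alkenyldiazomethane 13, which Rh2(OAc)4 turns into an alkenyl carbene that cyclopropanates the terminal 1,1-disubstituted alkene of 11 to give cis-divinylcyclopropane 14, and on heating 14 rearranges through the boat transition state, cleaving C6–C8 and forming C1–C10 with release of the cyclopropane strain. The closest known reaction type is the tandem carbene cyclopropanation/Cope rearrangement (formal [4+3] cycloaddition of alkenyl carbenes with 1,3-dienes), here with the carbene generated from a sulfonylhydrazone. The temporary three-membered ring is closed by [2+1] carbene addition and the seven-membered ring by the [3,3]-sigmatropic shift of the array C1=C5–C6/C8–C9=C10; ring A is already present, so this is the last ring of the skeleton. C10 relative to C1 follows from the boat geometry: the (E)-acyloxy group lies exo and the C1 methyl, which is cis to the cyclopropane on the ring alkene, lies endo, so the tiglate and CH3 end up trans across the new bond. The absolute sense at C1/C10 (bond formation on the ring face that carries the C4 oxygen) is relayed from C4 through the cyclopropane: the bulky OSiEt3 group is expected to hold the dirhodium unit on the isopropyl side of the twisted alkenyl carbene so that the diene adds from the face remote from quaternary C4. The step needs site selectivity (the enol ester alkene of 11 is deactivated), cis selectivity in the cyclopropanation (the usual preference of unstabilised aryl and alkenyl carbenes with Rh2(OAc)4) and face selectivity, the last being the least certain.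

Step 7
Reactants: 15 bicyclic diene
Product: 17 (3S,3aS,4S,8R,8aS)-4-hydroxy-6,8a-dimethyl-3-(propan-2-yl)-3-[(triethylsilyl)oxy]-1,2,3,3a,4,5,8,8a-octahydroazulen-8-yl (2E)-2-methylbut-2-enoate, via C6 alkylborane 16 (not isolated)
Conditions: BH3·THF (1.2 equiv), THF, 0 °C; then NaBO3·4H2O, THF/H2O, rt
Reagents that add atoms: sodium perborate, [Na+].[O-]OB=O
Why: Hydroboration–oxidation: syn addition of H–B across C5=C6 with boron on the less substituted C6, from the face opposite the C1 methyl and the C4 isopropyl group (the selectivity known for alkenes next to an angular methyl), should give H-5 and the C6 oxygen cis to each other and trans to CH3-1 after oxidation with retention; C8=C9 is deactivated by its allylic acyloxy group and shielded at C9 by the neopentylic C10, and perborate spares the ester.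

Step 8
Reactants: 18 4-hydroxybenzoic acid
Product: 20 4-[(tert-butyldimethylsilyl)oxy]benzoic acid, via bis-silyl compound 19 (not isolated)
Conditions: TBSCl (2.3 equiv), imidazole, DMF, rt; then AcOH/THF/H2O, rt
Reagents that add atoms: tert-butyldimethylsilyl chloride, CC(C)(C)[Si](C)(C)Cl
Why: Exhaustive silylation followed by mild hydrolysis of the far more labile silyl ester leaves the aryl silyl ether (standard protection of a phenolic acid).

Step 9
Reactants: 17 alcohol; 20 protected acid
Product: 21 (3S,3aS,4S,8R,8aS)-6,8a-dimethyl-8-{[(2E)-2-methylbut-2-enoyl]oxy}-3-(propan-2-yl)-3-[(triethylsilyl)oxy]-1,2,3,3a,4,5,8,8a-octahydroazulen-4-yl 4-[(tert-butyldimethylsilyl)oxy]benzoate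
Conditions: DCC, DMAP, CH2Cl2, rt → 40 °C
Reagents that add atoms: none
Why: Carbodiimide/DMAP (Steglich) esterification of the only free hydroxyl; the C6 configuration is retained because its C–O bond is not touched.

Step 10
Reactants: 21 bis-silyl diester
Product: 22 target, (3S,3aS,4S,8R,8aS)-3-hydroxy-6,8a-dimethyl-8-{[(2E)-2-methylbut-2-enoyl]oxy}-3-(propan-2-yl)-1,2,3,3a,4,5,8,8a-octahydroazulen-4-yl 4-hydroxybenzoate
Conditions: HF·pyridine, pyridine/THF, 0 °C → rt
Reagents that add atoms: none
Why: Fluoride cleaves the aryl tert-butyldimethylsilyl and the tertiary triethylsilyl ethers (Si–F bond formation) under buffered conditions that should leave both carboxylic esters and the allylic system intact.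

Compound list
1 | (R)-(−)-terpinen-4-ol, (1R)-4-methyl-1-(propan-2-yl)cyclohex-3-en-1-ol | CC1=CC[C@@](O)(C(C)C)CC1 | starting material
2 | triethyl{[(1R)-4-methyl-1-(propan-2-yl)cyclohex-3-en-1-yl]oxy}silane | CC1=CC[C@@](O[Si](CC)(CC)CC)(C(C)C)CC1 | intermediate
3 | secondary ozonide of 2, 1-methyl-4-(propan-2-yl)-4-[(triethylsilyl)oxy]-7,8,9-trioxabicyclo[4.2.1]nonane (silyloxy carbon as in 2; bridgeheads not controlled) | CC12CC[C@](O[Si](CC)(CC)CC)(C(C)C)CC(OO1)O2 | intermediate
4 | (3R)-6-oxo-3-(propan-2-yl)-3-[(triethylsilyl)oxy]heptanal | O=CC[C@@](O[Si](CC)(CC)CC)(C(C)C)CCC(C)=O | intermediate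
5 | aldol adduct, 2-hydroxy-2-methyl-5-(propan-2-yl)-5-[(triethylsilyl)oxy]cyclopentane-1-carbaldehyde (silyloxy carbon as in 4; the other two centres not controlled) | O=CC1[C@@](O[Si](CC)(CC)CC)(C(C)C)CCC1(C)O | intermediate
6 | (5S)-2-methyl-5-(propan-2-yl)-5-[(triethylsilyl)oxy]cyclopent-1-ene-1-carbaldehyde | O=CC1=C(C)CC[C@]1(O[Si](CC)(CC)CC)C(C)C | intermediate
7 | N'-{(E)-[(5S)-2-methyl-5-(propan-2-yl)-5-[(triethylsilyl)oxy]cyclopent-1-en-1-yl]methylidene}-2-(trifluoromethyl)benzenesulfonohydrazide | FC(F)(F)c1ccccc1S(=O)(=O)N/N=C/C1=C(C)CC[C@]1(O[Si](CC)(CC)CC)C(C)C | intermediate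
8 | 3-methylbut-2-enal (prenal) | CC(C)=CC=O | starting material
9 | (2E)-2-methylbut-2-enoyl chloride (tigloyl chloride) | C/C=C(\C)C(Cl)=O | starting material
10 | potassium (1E)-3-methylbuta-1,3-dien-1-olate | [K+].[O-]/C=C/C(C)=C | intermediate
11 | (1E)-3-methylbuta-1,3-dien-1-yl (2E)-2-methylbut-2-enoate | C/C=C(\C)C(=O)O/C=C/C(C)=C | intermediate
12 | sodium salt of hydrazone 7 | [Na+].FC(F)(F)c1ccccc1S(=O)(=O)[N-]/N=C/C1=C(C)CC[C@]1(O[Si](CC)(CC)CC)C(C)C | intermediate
13 | {[(1S)-2-(diazomethyl)-3-methyl-1-(propan-2-yl)cyclopent-2-en-1-yl]oxy}triethylsilane | [N-]=[N+]=CC1=C(C)CC[C@]1(O[Si](CC)(CC)CC)C(C)C | intermediate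
14 | (1E)-2-[(1S,2R)-1-methyl-2-{(5S)-2-methyl-5-(propan-2-yl)-5-[(triethylsilyl)oxy]cyclopent-1-en-1-yl}cyclopropyl]ethenyl (2E)-2-methylbut-2-enoate (cis-divinylcyclopropane) | C/C=C(\C)C(=O)O/C=C/[C@@]1(C)C[C@H]1C1=C(C)CC[C@]1(O[Si](CC)(CC)CC)C(C)C | intermediate
15 | (3S,8R,8aS)-6,8a-dimethyl-3-(propan-2-yl)-3-[(triethylsilyl)oxy]-1,2,3,5,8,8a-hexahydroazulen-8-yl (2E)-2-methylbut-2-enoate | C/C=C(\C)C(=O)O[C@@H]1C=C(C)CC=C2[C@]1(C)CC[C@]2(O[Si](CC)(CC)CC)C(C)C | intermediate
16 | C6 alkylborane of 15 (shown as the monoalkylborane; boron cis to H-5 and trans to CH3-1) | C/C=C(\C)C(=O)O[C@@H]1C=C(C)C[C@H](B)[C@@H]2[C@]1(C)CC[C@]2(O[Si](CC)(CC)CC)C(C)C | intermediate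
17 | (3S,3aS,4S,8R,8aS)-4-hydroxy-6,8a-dimethyl-3-(propan-2-yl)-3-[(triethylsilyl)oxy]-1,2,3,3a,4,5,8,8a-octahydroazulen-8-yl (2E)-2-methylbut-2-enoate | C/C=C(\C)C(=O)O[C@@H]1C=C(C)C[C@H](O)[C@@H]2[C@]1(C)CC[C@]2(O[Si](CC)(CC)CC)C(C)C | intermediate
18 | 4-hydroxybenzoic acid | OC(=O)c1ccc(O)cc1 | starting material
19 | tert-butyldimethylsilyl 4-[(tert-butyldimethylsilyl)oxy]benzoate | CC(C)(C)[Si](C)(C)OC(=O)c1ccc(O[Si](C)(C)C(C)(C)C)cc1 | intermediate
20 | 4-[(tert-butyldimethylsilyl)oxy]benzoic acid | OC(=O)c1ccc(O[Si](C)(C)C(C)(C)C)cc1 | intermediate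
21 | (3S,3aS,4S,8R,8aS)-6,8a-dimethyl-8-{[(2E)-2-methylbut-2-enoyl]oxy}-3-(propan-2-yl)-3-[(triethylsilyl)oxy]-1,2,3,3a,4,5,8,8a-octahydroazulen-4-yl 4-[(tert-butyldimethylsilyl)oxy]benzoate | C/C=C(\C)C(=O)O[C@@H]1C=C(C)C[C@H](OC(=O)c2ccc(O[Si](C)(C)C(C)(C)C)cc2)[C@@H]2[C@]1(C)CC[C@]2(O[Si](CC)(CC)CC)C(C)C | intermediate
22 | (3S,3aS,4S,8R,8aS)-3-hydroxy-6,8a-dimethyl-8-{[(2E)-2-methylbut-2-enoyl]oxy}-3-(propan-2-yl)-1,2,3,3a,4,5,8,8a-octahydroazulen-4-yl 4-hydroxybenzoate | C/C=C(\C)C(=O)O[C@@H]1C=C(C)C[C@H](OC(=O)c2ccc(O)cc2)[C@@H]2[C@]1(C)CC[C@]2(O)C(C)C | target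

Total step count: 10. Longest linear sequence: 8 steps (steps 1, 2, 3, 4, 6, 7, 9, 10).

The three steps most likely to fail

Step 6 (key step). The diene may approach the carbene without enough face preference relative to C4, the cyclopropanation may give the trans isomer (which does not rearrange at this temperature), or the alkenyldiazomethane may close to a 3H-pyrazole before the metal captures it. The fallback sets out from 6 and returns at 15, with the roles of the partners reversed and the face chosen by a chiral catalyst. Wittig methylenation of 6 (Ph3P=CH2) gives triethyl{[(1S)-2-ethenyl-3-methyl-1-(propan-2-yl)cyclopent-2-en-1-yl]oxy}silane F1, which now serves as the diene. The carbene partner becomes a donor–acceptor alkenyldiazoacetate: methyl diazoacetate and 2-oxoethyl acetate are joined (DBU) to methyl 4-acetoxy-2-diazo-3-hydroxybutanoate F2, which is dehydrated (POCl3, Et3N) to methyl (3E)-4-acetoxy-2-diazobut-3-enoate F3. With Rh2(S-DOSP)4, that is tetrakis[(S)-N-(4-dodecylphenylsulfonyl)prolinato]dirhodium, in hexane at −40 °C and then heating, F1 and F3 should give the same cyclopropanation/Cope sequence. The ester (trans to the alkene substituent) fixes the cis geometry and the catalyst selects the face of the terminal vinyl group; the opposite catalyst enantiomer is used if the sense proves mismatched. The product is methyl (3S,8R,8aS)-8-acetoxy-8a-methyl-3-(propan-2-yl)-3-[(triethylsilyl)oxy]-1,2,3,5,8,8a-hexahydroazulene-6-carboxylate F4. DIBAL-H reduces both esters to (3S,8R,8aS)-6-(hydroxymethyl)-8a-methyl-3-(propan-2-yl)-3-[(triethylsilyl)oxy]-1,2,3,5,8,8a-hexahydroazulen-8-ol F5. Selective mesylation of the primary allylic hydroxyl (MsCl, collidine, −20 °C) gives the primary allylic mesylate F6, and LiEt3BH displaces it to give (3S,8R,8aS)-6,8a-dimethyl-3-(propan-2-yl)-3-[(triethylsilyl)oxy]-1,2,3,5,8,8a-hexahydroazulen-8-ol F7, which 9 (Et3N, DMAP) acylates to 15.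

Step 7. The borane may attack the C8=C9 alkene in competition (followed by loss of the allylic tiglate), or add from the wrong face of C5=C6. The fallback sets out from 6, passes through diene F1 and diazo ester F3 to bicyclic ester F4 as described above, and returns at 21; it hydroborates while C8=C9 is still an unreactive enoate. BH3·THF then NaBO3 on F4 should give methyl (3S,3aS,4S,8R,8aS)-8-acetoxy-4-hydroxy-8a-methyl-3-(propan-2-yl)-3-[(triethylsilyl)oxy]-1,2,3,3a,4,5,8,8a-octahydroazulene-6-carboxylate F8. DIBAL-H gives (3S,3aS,4S,8R,8aS)-6-(hydroxymethyl)-8a-methyl-3-(propan-2-yl)-3-[(triethylsilyl)oxy]-1,2,3,3a,4,5,8,8a-octahydroazulene-4,8-diol F9. Selective mesylation of its primary allylic hydroxyl gives the primary allylic mesylate F10, and LiEt3BH gives (3S,3aS,4S,8R,8aS)-6,8a-dimethyl-3-(propan-2-yl)-3-[(triethylsilyl)oxy]-1,2,3,3a,4,5,8,8a-octahydroazulene-4,8-diol F11. DCC/DMAP esterification with 20 at the less hindered C6 hydroxyl (the C10 carbinol is neopentylic) gives the C6 monoester F12, and 9 with DMAP then acylates the C10 hydroxyl to 21.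

Step 3. The enamine may expel the β-silyloxy group instead of closing the ring, or the aldol adduct may dehydrate toward C4. The fallback sets out from 4 and returns at 6 without new compounds, by separating addition and elimination. Catalytic proline in DMSO at rt should stop at aldol adduct 5, which is isolated. Its only free hydroxyl is then activated with methyl N-(triethylammoniumsulfonyl)carbamate (PhMe, 50 °C) and eliminated toward the epimerisable aldehyde α-carbon to give 6; the silyl ether cannot leave by this route.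

Further compounds
F1 | step 6 | triethyl{[(1S)-2-ethenyl-3-methyl-1-(propan-2-yl)cyclopent-2-en-1-yl]oxy}silane | C=CC1=C(C)CC[C@]1(O[Si](CC)(CC)CC)C(C)C
F2 | step 6 | methyl 4-acetoxy-2-diazo-3-hydroxybutanoate (racemic) | COC(=O)C(=[N+]=[N-])C(O)COC(C)=O
F3 | step 6 | methyl (3E)-4-acetoxy-2-diazobut-3-enoate | COC(=O)C(=[N+]=[N-])/C=C/OC(C)=O
F4 | step 6 | methyl (3S,8R,8aS)-8-acetoxy-8a-methyl-3-(propan-2-yl)-3-[(triethylsilyl)oxy]-1,2,3,5,8,8a-hexahydroazulene-6-carboxylate | CC(=O)O[C@@H]1C=C(C(=O)OC)CC=C2[C@]1(C)CC[C@]2(O[Si](CC)(CC)CC)C(C)C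
F5 | step 6 | (3S,8R,8aS)-6-(hydroxymethyl)-8a-methyl-3-(propan-2-yl)-3-[(triethylsilyl)oxy]-1,2,3,5,8,8a-hexahydroazulen-8-ol | O[C@@H]1C=C(CO)CC=C2[C@]1(C)CC[C@]2(O[Si](CC)(CC)CC)C(C)C
F6 | step 6 | primary allylic mesylate of F5 | O[C@@H]1C=C(COS(C)(=O)=O)CC=C2[C@]1(C)CC[C@]2(O[Si](CC)(CC)CC)C(C)C
F7 | step 6 | (3S,8R,8aS)-6,8a-dimethyl-3-(propan-2-yl)-3-[(triethylsilyl)oxy]-1,2,3,5,8,8a-hexahydroazulen-8-ol | O[C@@H]1C=C(C)CC=C2[C@]1(C)CC[C@]2(O[Si](CC)(CC)CC)C(C)C
F8 | step 7 | methyl (3S,3aS,4S,8R,8aS)-8-acetoxy-4-hydroxy-8a-methyl-3-(propan-2-yl)-3-[(triethylsilyl)oxy]-1,2,3,3a,4,5,8,8a-octahydroazulene-6-carboxylate | CC(=O)O[C@@H]1C=C(C(=O)OC)C[C@H](O)[C@@H]2[C@]1(C)CC[C@]2(O[Si](CC)(CC)CC)C(C)C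
F9 | step 7 | (3S,3aS,4S,8R,8aS)-6-(hydroxymethyl)-8a-methyl-3-(propan-2-yl)-3-[(triethylsilyl)oxy]-1,2,3,3a,4,5,8,8a-octahydroazulene-4,8-diol | O[C@@H]1C=C(CO)C[C@H](O)[C@@H]2[C@]1(C)CC[C@]2(O[Si](CC)(CC)CC)C(C)C
F10 | step 7 | primary allylic mesylate of F9 | O[C@@H]1C=C(COS(C)(=O)=O)C[C@H](O)[C@@H]2[C@]1(C)CC[C@]2(O[Si](CC)(CC)CC)C(C)C
F11 | step 7 | (3S,3aS,4S,8R,8aS)-6,8a-dimethyl-3-(propan-2-yl)-3-[(triethylsilyl)oxy]-1,2,3,3a,4,5,8,8a-octahydroazulene-4,8-diol | O[C@@H]1C=C(C)C[C@H](O)[C@@H]2[C@]1(C)CC[C@]2(O[Si](CC)(CC)CC)C(C)C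
F12 | step 7 | (3S,3aS,4S,8R,8aS)-8-hydroxy-6,8a-dimethyl-3-(propan-2-yl)-3-[(triethylsilyl)oxy]-1,2,3,3a,4,5,8,8a-octahydroazulen-4-yl 4-[(tert-butyldimethylsilyl)oxy]benzoate | O[C@@H]1C=C(C)C[C@H](OC(=O)c2ccc(O[Si](C)(C)C(C)(C)C)cc2)[C@@H]2[C@]1(C)CC[C@]2(O[Si](CC)(CC)CC)C(C)C
F0 | step 3 | none | none
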